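**Plan** (labdane numbering: ring A = C1–C5 and C10, ring B = C5–C10, side chain C11–C16, C20 = methyl on C10)

- Retrosynthetic cuts, in order: ester O–acyl bond; C13=C14; C11–C12; C9=C11; ring A at C3–C4; C10–C1 and C10–C20, leading back to (S)-carvone (1).
- Forward: ring B is the carvone ring. Two enolate alkylations build quaternary C10 (methyl, then a propargyl arm that becomes the 3-oxopropyl arm). Ring A closes by joining aldehyde carbon C3 to C4. The side chain is then grown from the C9 ketone.
- Enabling feature: the gem-dimethyl carbon C4 of ring A lies between the ring-fusion methine C5 and the carbinol carbon C3. C4 with C5 is the isopropenyl-bearing stereocentre of carvone, so hydrogen-atom transfer to that alkene gives a tertiary C4 radical held 1,6 to an aldehyde on C10. One 6-exo closure makes ring A, the quaternary carbon and the C3–O function.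
- Stereochemistry: C5 from (S)-carvone; C10 by alkylation anti to the isopropenyl group; C9 by hydroboration anti to the C10 methyl; C3 by equatorial hydride delivery (axial alcohol); 13E by Horner–Wadsworth–Emmons olefination; the ester stereocentre from (S)-3-methylpentanoic acid.

Key step: step 4

Remark: the SMILES fixes 3S,5S,9R,10S, i.e. an ent-labdane core whose C3 hydroxyl is axial and trans to the C10 methyl; the route is built for this arrangement. (S)-Carvone and (S)-3-methylpentanoic acid are taken as commercial.

**Step 1**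
Reactants: 1 (S)-carvone; 2 iodomethane
Product: 4 (5S)-2,6-dimethyl-5-(prop-1-en-2-yl)cyclohex-2-en-1-one (6-methylcarvone; C6 epimers), via lithium dienolate 3 (not isolated)
Conditions: LiN(i-Pr)2, THF, −78 °C; MeI, −78 to 0 °C
Reagents that add atoms: iodomethane (2), CI
Why: Kinetic deprotonation at C6 (alpha-prime) and SN2 methylation of the cross-conjugated lithium dienolate (ketone enolate alkylation); the new centre forms as an epimer mixture of no consequence, because it becomes the enolate carbon again in step 2.

**Step 2**
Reactants: 4 6-methylcarvone; 5 3-bromoprop-1-yne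
Product: 7 (5R,6R)-2,6-dimethyl-5-(prop-1-en-2-yl)-6-(prop-2-yn-1-yl)cyclohex-2-en-1-one, via lithium dienolate 6 (not isolated)
Conditions: LiN(i-Pr)2, THF, −78 °C; propargyl bromide, −78 °C to rt
Reagents that add atoms: 3-bromoprop-1-yne (5), C#CCBr
Why: Enolate alkylation in which the electrophile should enter anti to the neighbouring isopropenyl group, so the quaternary carbon (later C10) carries its methyl cis and its three-carbon arm trans to that group, as a trans ring fusion requires.

**Step 3**
Reactants: 7 propargyl ketone
Product: 9 3-[(1R,6R)-1,3-dimethyl-2-oxo-6-(prop-1-en-2-yl)cyclohex-3-en-1-yl]propanal, via alkenylborane 8 (not isolated)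
Conditions: Cy2BH, THF, 0 °C; then H2O2, pH 7 phosphate buffer, 0 °C to rt
Reagents that add atoms: hydrogen peroxide, OO
Why: Monohydroboration–oxidation of a terminal alkyne; the bulky dialkylborane should add syn and anti-Markovnikov to the alkyne faster than to the hindered 1,1-disubstituted alkene or the hindered conjugated ketone, and buffered oxidation of the alkenylborane gives the aldehyde without epoxidising the enone.

**Step 4**
Reactants: 9 keto aldehyde
Product: 10 (4aR,6R,8aR)-6-hydroxy-2,5,5,8a-tetramethyl-4a,5,6,7,8,8a-hexahydronaphthalen-1(4H)-one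
Conditions: Fe(acac)3 (30 mol %), PhSiH3 (slow addition), EtOH (0.02 M), 60 °C
Reagents that add atoms: none
Why: Fe(acac)3 and PhSiH3 in ethanol form an iron hydride that transfers a hydrogen atom to the CH2 terminus of the isopropenyl group (Markovnikov), giving the tertiary C4 radical; this adds to the aldehyde carbon C3, and the alkoxy radical is reduced by divalent iron and protonated by ethanol, which returns trivalent iron. The closest known reaction type is the iron-hydride HAT reductive cyclisation of alkene-tethered ketones, together with the iron-catalysed radical addition of unactivated alkenes to aldehydes. Ring A closes in the 6-exo-trig mode onto the C=O group through a chair in which C4 and C1 are both equatorial on ring B, so the trans fusion already fixed at C5 and C10 is kept. The only new stereocentre is C3: the chair with the carbonyl oxygen pseudo-equatorial is expected to prevail and give the equatorial (6R) alcohol, and since C3 is reset in steps 6 and 7 either epimer is usable. The step needs chemoselectivity: hydrogen-atom transfer to the electron-rich 1,1-disubstituted alkene and not to the electron-poor enone alkene, attack at the aldehyde and not at the C9 ketone (a four-membered ring), and ring closure ahead of reduction of the radical. The electronic difference between the alkenes, the tether length, high dilution and slow silane addition should secure these.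

**Step 5**
Reactants: 10 hydroxy enone; 11 methyltriphenylphosphonium bromide
Product: 12 (2R,4aR,8aS)-1,1,4a,6-tetramethyl-5-methylidene-1,2,3,4,4a,5,8,8a-octahydronaphthalen-2-ol
Conditions: Ph3PCH3Br, KOt-Bu, toluene, 90 °C
Reagents that add atoms: methyltriphenylphosphonium bromide (11), C[P+](c1ccccc1)(c1ccccc1)c1ccccc1.[Br-]
Why: Wittig methylenation of the hindered C9 ketone with the non-stabilised ylide at elevated temperature should give the 7,9(11)-diene; no stereocentre is formed and any C3 epimer of 10 is carried along.

**Step 6**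
Reactants: 12 hydroxy diene
Product: 13 (4aR,8aS)-1,1,4a,6-tetramethyl-5-methylidene-3,4,4a,5,8,8a-hexahydronaphthalen-2(1H)-one
Conditions: DMP (triacetoxyperiodinane), pyridine, CH2Cl2, 0 °C to rt
Reagents that add atoms: none
Why: Buffered hypervalent-iodine oxidation of the secondary alcohol leaves the acid-sensitive 1,3-diene untouched and merges both C3 epimers into one ketone.

**Step 7**
Reactants: 13 keto diene
Product: 14 (2S,4aR,8aS)-1,1,4a,6-tetramethyl-5-methylidene-1,2,3,4,4a,5,8,8a-octahydronaphthalen-2-ol
Conditions: LiBH(s-Bu)3 (L-Selectride), THF, −78 °C; then H2O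
Reagents that add atoms: none
Why: Diastereoselective ketone reduction; the bulky trialkylborohydride cannot use the axial trajectory past the axial hydrogens on C1 and C5 and should deliver hydride along the equatorial one, giving the axial alcohol trans to the angular methyl, the usual outcome for 4,4-dimethyl-3-oxo trans-decalins.

**Step 8**
Reactants: 14 axial hydroxy diene; 15 1-bromopropan-2-one
Product: 17 4-[(1R,4aS,6S,8aS)-6-hydroxy-2,5,5,8a-tetramethyl-1,4,4a,5,6,7,8,8a-octahydronaphthalen-1-yl]butan-2-one, via C11-boryl O-boryl adduct 16 (not isolated)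
Conditions: 9-BBN-H (2.2 equiv), THF, rt to 40 °C; then BrCH2COCH3, potassium 2,6-di-tert-butylphenoxide, THF, 0 °C to rt; H2O
Reagents that add atoms: 1-bromopropan-2-one (15), CC(=O)CBr
Why: Hydroboration followed by alpha-alkylation of an alpha-halo ketone with a B-alkyl-9-BBN (ate complex, 1,2-migration of the primary alkyl group with loss of bromide, protonolysis of the boron enolate by the phenol); 9-BBN should place boron on terminal C11 and hydrogen on C9 from the face opposite the axial C10 methyl, which sets C9 with the side chain cis to that methyl, while the first equivalent masks the hydroxyl as its borinate.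

**Step 9**
Reactants: 17 methyl ketone; 18 triethyl phosphonoacetate
Product: 19 ethyl (2E)-5-[(1R,4aS,6S,8aS)-6-hydroxy-2,5,5,8a-tetramethyl-1,4,4a,5,6,7,8,8a-octahydronaphthalen-1-yl]-3-methylpent-2-enoate
Conditions: (EtO)2P(O)CH2CO2Et, NaH (anion preformed, no excess NaH), THF, 0 °C to reflux
Reagents that add atoms: triethyl phosphonoacetate (18), CCOC(=O)CP(=O)(OCC)OCC
Why: Horner–Wadsworth–Emmons olefination of a methyl ketone; the E isomer (chain trans to the ester) should predominate and is separated from the Z isomer by chromatography, and the preformed phosphonate anion is too weak a base to deprotonate the hindered hydroxyl.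

**Step 10**
Reactants: 19 E-enoate
Product: 20 (2S,4aS,5R,8aS)-5-[(3E)-5-hydroxy-3-methylpent-3-en-1-yl]-1,1,4a,6-tetramethyl-1,2,3,4,4a,5,8,8a-octahydronaphthalen-2-ol
Conditions: i-Bu2AlH, CH2Cl2, −78 to 0 °C; aqueous KNaC4H4O6 work-up
Reagents that add atoms: none
Why: 1,2-Reduction of the conjugated ester to the allylic alcohol with the aluminium hydride at low temperature leaves both trisubstituted alkenes and the alkene geometry untouched.

**Step 11**
Reactants: 20 diol; 21 (3S)-3-methylpentanoic acid
Product: 22 (2E)-5-[(1R,4aS,6S,8aS)-6-hydroxy-2,5,5,8a-tetramethyl-1,4,4a,5,6,7,8,8a-octahydronaphthalen-1-yl]-3-methylpent-2-en-1-yl (3S)-3-methylpentanoate (target)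
Conditions: (S)-3-methylpentanoic acid (1.05 equiv), DIC, DMAP (cat.), CH2Cl2, 0 °C
Reagents that add atoms: (3S)-3-methylpentanoic acid (21), CC[C@H](C)CC(=O)O
Why: Carbodiimide-mediated (Steglich) esterification; the primary allylic hydroxyl should be acylated far faster than the axial C3 hydroxyl flanked by the gem-dimethyl carbon, and the beta-stereocentre of the acid cannot epimerise under these conditions.

**Compound list**

1 | (S)-carvone, (5S)-2-methyl-5-(prop-1-en-2-yl)cyclohex-2-en-1-one | CC1=CC[C@@H](CC1=O)C(C)=C | starting material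
2 | iodomethane | CI | starting material
3 | lithium cross-conjugated dienolate of 1 (C6 deprotonated) | [Li]OC1=C[C@@H](C(C)=C)CC=C1C | intermediate (not isolated)
4 | (5S)-2,6-dimethyl-5-(prop-1-en-2-yl)cyclohex-2-en-1-one (C6 epimers) | O=C1C(C)=CC[C@H](C(C)=C)C1C | intermediate
5 | 3-bromoprop-1-yne | C#CCBr | starting material
6 | lithium cross-conjugated dienolate of 4 | [Li]OC1=C(C)[C@@H](C(C)=C)CC=C1C | intermediate (not isolated)
7 | (5R,6R)-2,6-dimethyl-5-(prop-1-en-2-yl)-6-(prop-2-yn-1-yl)cyclohex-2-en-1-one (propargyl trans to isopropenyl) | O=C1C(C)=CC[C@H](C(C)=C)[C@@]1(C)CC#C | intermediate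
8 | (E)-alkenyl(dicyclohexyl)borane from 7 | O=C1C(C)=CC[C@H](C(C)=C)[C@@]1(C)C/C=C/B(C2CCCCC2)C2CCCCC2 | intermediate (not isolated)
9 | 3-[(1R,6R)-1,3-dimethyl-2-oxo-6-(prop-1-en-2-yl)cyclohex-3-en-1-yl]propanal | O=C1C(C)=CC[C@H](C(C)=C)[C@@]1(C)CCC=O | intermediate
10 | (4aR,6R,8aR)-6-hydroxy-2,5,5,8a-tetramethyl-4a,5,6,7,8,8a-hexahydronaphthalen-1(4H)-one (trans-fused; equatorial hydroxyl expected; the 6S epimer is equally usable) | O=C1C(C)=CC[C@@H]2C(C)(C)[C@H](O)CC[C@@]12C | intermediate
11 | methyltriphenylphosphonium bromide | C[P+](c1ccccc1)(c1ccccc1)c1ccccc1.[Br-] | starting material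
12 | (2R,4aR,8aS)-1,1,4a,6-tetramethyl-5-methylidene-1,2,3,4,4a,5,8,8a-octahydronaphthalen-2-ol | C=C1C(C)=CC[C@@H]2C(C)(C)[C@H](O)CC[C@@]12C | intermediate
13 | (4aR,8aS)-1,1,4a,6-tetramethyl-5-methylidene-3,4,4a,5,8,8a-hexahydronaphthalen-2(1H)-one | C=C1C(C)=CC[C@@H]2C(C)(C)C(=O)CC[C@@]12C | intermediate
14 | (2S,4aR,8aS)-1,1,4a,6-tetramethyl-5-methylidene-1,2,3,4,4a,5,8,8a-octahydronaphthalen-2-ol (axial hydroxyl) | C=C1C(C)=CC[C@@H]2C(C)(C)[C@@H](O)CC[C@@]12C | intermediate
15 | 1-bromopropan-2-one | CC(=O)CBr | starting material
16 | adduct of 14 carrying 9-borabicyclo[3.3.1]nonan-9-yl groups on C11 and on the C3 oxygen | C(B3C4CCCC3CCC4)[C@@H]1C(C)=CC[C@@H]2C(C)(C)[C@@H](OB5C6CCCC5CCC6)CC[C@@]12C | intermediate (not isolated)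
17 | 4-[(1R,4aS,6S,8aS)-6-hydroxy-2,5,5,8a-tetramethyl-1,4,4a,5,6,7,8,8a-octahydronaphthalen-1-yl]butan-2-one | CC(=O)CC[C@@H]1C(C)=CC[C@@H]2C(C)(C)[C@@H](O)CC[C@@]12C | intermediate
18 | triethyl phosphonoacetate | CCOC(=O)CP(=O)(OCC)OCC | starting material
19 | ethyl (2E)-5-[(1R,4aS,6S,8aS)-6-hydroxy-2,5,5,8a-tetramethyl-1,4,4a,5,6,7,8,8a-octahydronaphthalen-1-yl]-3-methylpent-2-enoate | CCOC(=O)/C=C(\C)CC[C@@H]1C(C)=CC[C@@H]2C(C)(C)[C@@H](O)CC[C@@]12C | intermediate
20 | (2S,4aS,5R,8aS)-5-[(3E)-5-hydroxy-3-methylpent-3-en-1-yl]-1,1,4a,6-tetramethyl-1,2,3,4,4a,5,8,8a-octahydronaphthalen-2-ol | OC/C=C(\C)CC[C@@H]1C(C)=CC[C@@H]2C(C)(C)[C@@H](O)CC[C@@]12C | intermediate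
21 | (3S)-3-methylpentanoic acid | CC[C@H](C)CC(=O)O | starting material
22 | (2E)-5-[(1R,4aS,6S,8aS)-6-hydroxy-2,5,5,8a-tetramethyl-1,4,4a,5,6,7,8,8a-octahydronaphthalen-1-yl]-3-methylpent-2-en-1-yl (3S)-3-methylpentanoate | CC[C@H](C)CC(=O)OC/C=C(\C)CC[C@@H]1C(C)=CC[C@@H]2C(C)(C)[C@@H](O)CC[C@@]12C | target

Total step count: 11. Longest linear sequence: 11 steps from (S)-carvone (1).

**Steps most likely to fail**

1. Step 4. The tertiary radical may be reduced by the iron hydride before it closes (net hydrogenation of the isopropenyl group), or the closure may revert by beta-scission faster than the alkoxy radical is reduced. Fallback: setting out from 9, Markovnikov addition of HBr (HBr in AcOH, CH2Cl2, 0 °C) would give the tertiary bromide F1. A tin-hydride chain (Bu3SnH by syringe pump, AIBN, benzene, 80 °C, high dilution) would then generate the same C4 radical by halogen abstraction. The alkoxy radical formed on 6-exo closure is trapped quickly by Bu3SnH, and the sequence comes back to the route at 10.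

2. Step 8. Ate-complex formation and 1,2-migration at the beta-branched C11 borane may be slow, so that reduction of bromoacetone by residual B–H or simple protodeboronation takes over. Fallback: setting out from 14, hydroboration with 9-BBN-H and oxidation (NaOH, H2O2) would give the 3,11-diol F3. Oxidation of the primary hydroxyl only (TEMPO, PhI(OAc)2, CH2Cl2) would give the hydroxy aldehyde F4. A Wittig reaction with the stabilised ylide Ph3P=CHC(O)CH3 (toluene, 60 °C) would give the E-enone F5. Conjugate reduction with [(Ph3P)CuH]6 (benzene, rt) would then come back to the route at 17.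

3. Step 5. The basic ylide may enolise the hindered enone (gamma-deprotonation) instead of adding to it, so that ketone is returned, partly deconjugated. Fallback: setting out from 10, addition of the weakly basic organocerium reagent from Me3SiCH2Li and CeCl3 (THF, −78 °C) would give the beta-hydroxysilane F2. Peterson elimination (KH, THF, rt) would come back to the route at 12.

**Further compounds**

F1 | step 4 | 3-[(1R,6S)-6-(2-bromopropan-2-yl)-1,3-dimethyl-2-oxocyclohex-3-en-1-yl]propanal | O=C1C(C)=CC[C@H](C(C)(C)Br)[C@@]1(C)CCC=O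
F2 | step 5 | (1R,4aR,6R,8aR)-2,5,5,8a-tetramethyl-1-[(trimethylsilyl)methyl]-1,4,4a,5,6,7,8,8a-octahydronaphthalene-1,6-diol (C1 configuration immaterial) | O[C@]1(C[Si](C)(C)C)C(C)=CC[C@@H]2C(C)(C)[C@H](O)CC[C@@]12C
F3 | step 8 | 3,11-diol: 5-(hydroxymethyl)-1,1,4a,6-tetramethyl-1,2,3,4,4a,5,8,8a-octahydronaphthalen-2-ol with the ring stereochemistry of 17 | OC[C@@H]1C(C)=CC[C@@H]2C(C)(C)[C@@H](O)CC[C@@]12C
F4 | step 8 | 6-hydroxy-2,5,5,8a-tetramethyl-1,4,4a,5,6,7,8,8a-octahydronaphthalene-1-carbaldehyde with the ring stereochemistry of 17 | O=C[C@@H]1C(C)=CC[C@@H]2C(C)(C)[C@@H](O)CC[C@@]12C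
F5 | step 8 | (3E)-4-[6-hydroxy-2,5,5,8a-tetramethyl-1,4,4a,5,6,7,8,8a-octahydronaphthalen-1-yl]but-3-en-2-one with the ring stereochemistry of 17 | CC(=O)/C=C/[C@@H]1C(C)=CC[C@@H]2C(C)(C)[C@@H](O)CC[C@@]12C
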